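**Retrosynthetic overview** (side-chain locants: C1' = ArOCH2, C2'/C3' = oxirane carbons, C4' = CH2, C5' = lactone CH–O, C6' = CH2, C7' = C(OH)CH3, C8' = lactone C=O)
1. The oxirane is closed last: the C3' tertiary alkoxide displaces a C2' mesylate with inversion. The γ-lactone forms one step earlier, by attack of C5'–OH on a C8' dioxolanone ester.
2. The C5' carbinol comes from a 1,3-anti reduction of a C5' ketone directed by C3'–OH; that β-hydroxy ketone is an unmasked 2-isoxazoline.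
3. Key step: hydroxyl-directed [3+2] cycloaddition of a nitrile oxide (C5'–C8', C7' already in place) to a 1,1-disubstituted allylic alcohol (C1'–C4', umbelliferone attached). It forms C4'–C5' and C3'–O and sets C3' from C2'.
4. The nitrile oxide comes from (R)-lactic acid (dioxolanone alkylation sets C7'). The allylic alcohol comes from D-mannitol-derived methyl (R)-glycerate acetonide (C2') and umbelliferone.
5. Ring order: dioxolanone (temporary) → isoxazoline → γ-lactone → oxirane; the coumarin is bought.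

Assumption: oxime 8 is used as its E/Z mixture, since both isomers give the same nitrile oxide.

**Step 1**
Reactants: 1 (R)-lactic acid; 2 pivalaldehyde
Product: 3 (2R,5R)-2-tert-butyl-5-methyl-1,3-dioxolan-4-one
Conditions: p-TsOH·H2O (cat.), H2SO4 (cat.), pentane, reflux, Dean–Stark; crystallise from pentane/Et2O at −78 °C
Reagents that add atoms: none
Why: Acid-catalysed acetalisation (Seebach self-regeneration of stereocentres) under thermodynamic control puts tert-butyl cis to methyl (about 4:1, upgraded by crystallisation), so the lactic acid centre fixes the acetal centre as 2R.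

**Step 2**
Reactants: 3 (2R,5R)-2-tert-butyl-5-methyl-1,3-dioxolan-4-one; 4 allyl bromide
Product: 6 (2R,5S)-2-tert-butyl-5-methyl-5-(prop-2-en-1-yl)-1,3-dioxolan-4-one, via lithium enolate 5 (not isolated)
Conditions: LiN(i-Pr)2, THF, −78 °C; then 4, −78 → −30 °C
Reagents that add atoms: none
Why: Enolate alkylation in which allyl bromide enters anti to tert-butyl, so the quaternary centre C7' is set with overall retention as 5S.

**Step 3**
Reactants: 6 (2R,5S)-2-tert-butyl-5-methyl-5-(prop-2-en-1-yl)-1,3-dioxolan-4-one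
Product: 8 2-[(2R,4S)-2-tert-butyl-4-methyl-5-oxo-1,3-dioxolan-4-yl]acetaldehyde oxime, via aldehyde 7 (not isolated)
Conditions: O3, CH2Cl2, −78 °C; Me2S, −78 °C → rt; then NH2OH·HCl (3 equiv), pyridine, EtOH, 0 °C → rt
Reagents that add atoms: hydroxylamine hydrochloride, Cl.NO
Why: Ozonolysis with reductive work-up gives the aldehyde, which condenses with hydroxylamine to the aldoxime; no stereocentre is touched.

**Step 4**
Reactants: 9 methyl (4R)-2,2-dimethyl-1,3-dioxolane-4-carboxylate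
Product: 11 1-[(4R)-2,2-dimethyl-1,3-dioxolan-4-yl]ethan-1-one, via Weinreb amide 10 (not isolated)
Conditions: MeNHOMe·HCl, i-PrMgCl, THF, −20 °C; then MeMgBr, −20 → 0 °C; aq. NH4Cl
Reagents that add atoms: methylmagnesium bromide, C[Mg]Br
Why: One-pot Weinreb ketone synthesis, in which the chelated tetrahedral adduct of the N-methoxy-N-methylamide collapses only on work-up, so addition stops at the methyl ketone and the α-centre is kept.

**Step 5**
Reactants: 11 1-[(4R)-2,2-dimethyl-1,3-dioxolan-4-yl]ethan-1-one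
Product: 13 (2S)-3-methylbut-3-ene-1,2-diol, via isopropenyl dioxolane 12 (not isolated)
Conditions: Ph3PCH3Br, KN(SiMe3)2, THF, 0 °C; 11, −78 → 0 °C; pentane work-up without concentration; then Dowex 50W-X8 (H+ form), MeOH/H2O, rt
Reagents that add atoms: methyltriphenylphosphonium bromide, C[P+](c1ccccc1)(c1ccccc1)c1ccccc1.[Br-]
Why: Wittig methylenation at low temperature installs the isopropenyl group, and the volatile acetonide is hydrolysed directly (acid-catalysed acetal cleavage) with the glycerate centre unchanged.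

**Step 6**
Reactants: 13 (2S)-3-methylbut-3-ene-1,2-diol; 14 umbelliferone (7-hydroxy-2H-chromen-2-one)
Product: 15 7-{[(2S)-2-hydroxy-3-methylbut-3-en-1-yl]oxy}-2H-chromen-2-one
Conditions: PPh3, DIAD, THF, 0 °C → rt
Reagents that add atoms: none
Why: Mitsunobu etherification in which the acidic phenol is alkylated at the less hindered primary carbinol, leaving the secondary allylic centre (C2') untouched.

**Step 7**
Reactants: 8 2-[(2R,4S)-2-tert-butyl-4-methyl-5-oxo-1,3-dioxolan-4-yl]acetaldehyde oxime; 15 7-{[(2S)-2-hydroxy-3-methylbut-3-en-1-yl]oxy}-2H-chromen-2-one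
Product: 19 (2R,5S)-2-tert-butyl-5-({(5R)-5-[(1R)-1-hydroxy-2-[(2-oxo-2H-chromen-7-yl)oxy]ethyl]-5-methyl-4,5-dihydro-1,2-oxazol-3-yl}methyl)-5-methyl-1,3-dioxolan-4-one, via hydroximoyl chloride 16 (not isolated), via bromomagnesium alkoxide 17 (not isolated), via nitrile oxide 18 (not isolated)
Conditions: 8, t-BuOCl, CH2Cl2, −78 °C; separately i-PrOH (3.3 equiv), EtMgBr (3.0 equiv), CH2Cl2, 0 °C, then 15; add the solution of 16 over 2 h, 0 °C → rt; aq. NH4Cl
Reagents that add atoms: none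
Why: Magnesium-alkoxide-directed nitrile oxide [3+2] cycloaddition (Kanemasa–Carreira), in which the alkoxide delivers the dipole oxygen to the disubstituted alkene carbon on the face syn to O–Mg with the carbinol hydrogen inside, giving the 5,5-disubstituted isoxazoline with C3' R (syn to the C2' hydroxyl).

**Step 8**
Reactants: 19 isoxazoline (name as in step 7)
Product: 21 (2R,5S)-2-tert-butyl-5-[(4R,5R)-4,5-dihydroxy-4-methyl-2-oxo-6-[(2-oxo-2H-chromen-7-yl)oxy]hexyl]-5-methyl-1,3-dioxolan-4-one, via hydroxy imine 20 (not isolated)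
Conditions: Mo(CO)6, MeCN/H2O (15:1), 80 °C
Reagents that add atoms: water, O
Why: Mo(CO)6-mediated reductive N–O cleavage and hydrolysis of the β-hydroxy imine unmask the isoxazoline as the β-hydroxy ketone without touching the coumarin alkene or any stereocentre.

**Step 9**
Reactants: 21 β-hydroxy ketone diol (name as in step 8)
Product: 22 (2R,3R)-6-[(2R,4S)-2-tert-butyl-4-methyl-5-oxo-1,3-dioxolan-4-yl]-3-hydroxy-3-methyl-5-oxo-1-[(2-oxo-2H-chromen-7-yl)oxy]hexan-2-yl methanesulfonate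
Conditions: MsCl (1.1 equiv), Et3N, CH2Cl2, −20 °C
Reagents that add atoms: methanesulfonyl chloride, CS(=O)(=O)Cl
Why: Sulfonylation via sulfene is much faster at the secondary than at the tertiary hydroxyl, so only C2'–OH becomes the leaving group, which also stops the 1,2-diol from chelating boron in the next step.

**Step 10**
Reactants: 22 keto mesylate (name as in step 9)
Product: 24 (2R,3R)-3-hydroxy-4-[(2R,4S)-4-hydroxy-4-methyl-5-oxooxolan-2-yl]-3-methyl-1-[(2-oxo-2H-chromen-7-yl)oxy]butan-2-yl methanesulfonate, via hydroxy dioxolanone 23 (not isolated)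
Conditions: Me4NBH(OAc)3 (5 equiv), MeCN/AcOH (1:1), −30 °C; aq. NaHCO3 work-up; then PPTS (cat.), CH2Cl2, rt
Reagents that add atoms: none
Why: Evans–Saksena reduction in which the free tertiary C3' hydroxyl delivers hydride through a chair with the large C2' branch equatorial, giving the 1,3-anti C5' alcohol, which then lactonises onto the dioxolanone carbonyl with loss of pivalaldehyde (acid-catalysed translactonisation).

**Step 11**
Reactants: 24 lactone mesylate (name as in step 10)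
Product: 25 (3S,5S)-3-hydroxy-3-methyl-5-{[(2R,3S)-2-methyl-3-{[(2-oxo-2H-chromen-7-yl)oxy]methyl}oxiran-2-yl]methyl}oxolan-2-one
Conditions: DBU, CH2Cl2, 0 °C → rt
Reagents that add atoms: none
Why: Intramolecular Williamson (3-exo-tet) displacement of the mesylate by the adjacent tertiary alkoxide inverts C2' and closes the oxirane with ArOCH2 and the C4' methylene cis.

**Compound list**
1 | (R)-lactic acid | C[C@@H](O)C(=O)O | starting material
2 | pivalaldehyde (2,2-dimethylpropanal) | CC(C)(C)C=O | starting material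
3 | (2R,5R)-2-tert-butyl-5-methyl-1,3-dioxolan-4-one | C[C@H]1O[C@@H](C(C)(C)C)OC1=O | intermediate
4 | allyl bromide | C=CCBr | starting material
5 | lithium (2R)-2-tert-butyl-5-methyl-1,3-dioxol-4-olate | CC1=C([O-])O[C@H](C(C)(C)C)O1.[Li+] | intermediate
6 | (2R,5S)-2-tert-butyl-5-methyl-5-(prop-2-en-1-yl)-1,3-dioxolan-4-one | C=CC[C@]1(C)O[C@@H](C(C)(C)C)OC1=O | intermediate
7 | 2-[(2R,4S)-2-tert-butyl-4-methyl-5-oxo-1,3-dioxolan-4-yl]acetaldehyde | O=CC[C@]1(C)O[C@@H](C(C)(C)C)OC1=O | intermediate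
8 | 2-[(2R,4S)-2-tert-butyl-4-methyl-5-oxo-1,3-dioxolan-4-yl]acetaldehyde oxime (E/Z mixture) | ON=CC[C@]1(C)O[C@@H](C(C)(C)C)OC1=O | intermediate
9 | methyl (4R)-2,2-dimethyl-1,3-dioxolane-4-carboxylate | COC(=O)[C@H]1COC(C)(C)O1 | starting material
10 | (4R)-N-methoxy-N,2,2-trimethyl-1,3-dioxolane-4-carboxamide | CON(C)C(=O)[C@H]1COC(C)(C)O1 | intermediate
11 | 1-[(4R)-2,2-dimethyl-1,3-dioxolan-4-yl]ethan-1-one | CC(=O)[C@H]1COC(C)(C)O1 | intermediate
12 | (4S)-2,2-dimethyl-4-(prop-1-en-2-yl)-1,3-dioxolane | C=C(C)[C@H]1COC(C)(C)O1 | intermediate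
13 | (2S)-3-methylbut-3-ene-1,2-diol | C=C(C)[C@H](O)CO | intermediate
14 | umbelliferone (7-hydroxy-2H-chromen-2-one) | O=c1ccc2ccc(O)cc2o1 | starting material
15 | 7-{[(2S)-2-hydroxy-3-methylbut-3-en-1-yl]oxy}-2H-chromen-2-one | C=C(C)[C@H](O)COc1ccc2ccc(=O)oc2c1 | intermediate
16 | 2-[(2R,4S)-2-tert-butyl-4-methyl-5-oxo-1,3-dioxolan-4-yl]-N-hydroxyethanimidoyl chloride | ON=C(Cl)C[C@]1(C)O[C@@H](C(C)(C)C)OC1=O | intermediate
17 | bromomagnesium (2S)-3-methyl-1-[(2-oxo-2H-chromen-7-yl)oxy]but-3-en-2-olate | C=C(C)[C@H]([O-])COc1ccc2ccc(=O)oc2c1.[Mg+2].[Br-] | intermediate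
18 | 2-[(2R,4S)-2-tert-butyl-4-methyl-5-oxo-1,3-dioxolan-4-yl]acetonitrile oxide | [O-][N+]#CC[C@]1(C)O[C@@H](C(C)(C)C)OC1=O | intermediate
19 | (2R,5S)-2-tert-butyl-5-({(5R)-5-[(1R)-1-hydroxy-2-[(2-oxo-2H-chromen-7-yl)oxy]ethyl]-5-methyl-4,5-dihydro-1,2-oxazol-3-yl}methyl)-5-methyl-1,3-dioxolan-4-one | O=c1ccc2ccc(OC[C@@H](O)[C@@]3(C)CC(C[C@]4(C)O[C@@H](C(C)(C)C)OC4=O)=NO3)cc2o1 | intermediate
20 | (2R,5S)-2-tert-butyl-5-[(4R,5R)-4,5-dihydroxy-2-imino-4-methyl-6-[(2-oxo-2H-chromen-7-yl)oxy]hexyl]-5-methyl-1,3-dioxolan-4-one | O=c1ccc2ccc(OC[C@@H](O)[C@](C)(O)CC(=N)C[C@]3(C)O[C@@H](C(C)(C)C)OC3=O)cc2o1 | intermediate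
21 | (2R,5S)-2-tert-butyl-5-[(4R,5R)-4,5-dihydroxy-4-methyl-2-oxo-6-[(2-oxo-2H-chromen-7-yl)oxy]hexyl]-5-methyl-1,3-dioxolan-4-one | O=c1ccc2ccc(OC[C@@H](O)[C@](C)(O)CC(=O)C[C@]3(C)O[C@@H](C(C)(C)C)OC3=O)cc2o1 | intermediate
22 | (2R,3R)-6-[(2R,4S)-2-tert-butyl-4-methyl-5-oxo-1,3-dioxolan-4-yl]-3-hydroxy-3-methyl-5-oxo-1-[(2-oxo-2H-chromen-7-yl)oxy]hexan-2-yl methanesulfonate | O=c1ccc2ccc(OC[C@@H](OS(C)(=O)=O)[C@](C)(O)CC(=O)C[C@]3(C)O[C@@H](C(C)(C)C)OC3=O)cc2o1 | intermediate
23 | (2R,3R,5R)-6-[(2R,4S)-2-tert-butyl-4-methyl-5-oxo-1,3-dioxolan-4-yl]-3,5-dihydroxy-3-methyl-1-[(2-oxo-2H-chromen-7-yl)oxy]hexan-2-yl methanesulfonate | O=c1ccc2ccc(OC[C@@H](OS(C)(=O)=O)[C@](C)(O)C[C@@H](O)C[C@]3(C)O[C@@H](C(C)(C)C)OC3=O)cc2o1 | intermediate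
24 | (2R,3R)-3-hydroxy-4-[(2R,4S)-4-hydroxy-4-methyl-5-oxooxolan-2-yl]-3-methyl-1-[(2-oxo-2H-chromen-7-yl)oxy]butan-2-yl methanesulfonate | C[C@]1(O)C[C@@H](C[C@@](C)(O)[C@H](OS(C)(=O)=O)COc2ccc3ccc(=O)oc3c2)OC1=O | intermediate
25 | (3S,5S)-3-hydroxy-3-methyl-5-{[(2R,3S)-2-methyl-3-{[(2-oxo-2H-chromen-7-yl)oxy]methyl}oxiran-2-yl]methyl}oxolan-2-one | C[C@]1(O)C[C@@H](C[C@@]2(C)O[C@H]2COc2ccc3ccc(=O)oc3c2)OC1=O | target

**Total step count:** 11
**Longest linear sequence:** 8 steps (9 → 11 → 13 → 15 → 19 → 21 → 22 → 24 → 25; the branch from 1 is equally long)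

**Three steps most likely to fail**

Step 6 (Mitsunobu on an unprotected allylic 1,2-diol). The secondary allylic position or cyclodehydration may compete with primary etherification. Fallback, setting out from 13 and coming back at 15: sulfonylate only the primary hydroxyl (TsCl, Et3N, cat. Bu2SnO, CH2Cl2) to give (2S)-2-hydroxy-3-methylbut-3-en-1-yl 4-methylbenzenesulfonate F1. Then alkylate the phenoxide of 14 with it (K2CO3, DMF, 60 °C), directly or through the terminal epoxide formed in situ; both paths leave C2' untouched and give 15.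

Step 7 (directed cycloaddition). The coumarin lactone and the dioxolanone are exposed to magnesium alkoxides, and the facial selectivity on a 1,1-disubstituted alkene may be lower than for vinyl carbinols. Fallback, setting out from 13 and coming back at 19: protect the primary hydroxyl (TBSCl, imidazole, CH2Cl2) to give (2S)-1-{[tert-butyl(dimethyl)silyl]oxy}-3-methylbut-3-en-2-ol F2. Run the same magnesium-alkoxide-directed cycloaddition of 16 on this coumarin-free partner to give the silyl-protected isoxazoline F3. Remove the silyl group (TBAF, AcOH, THF) to give the isoxazoline diol F4. Introduce umbelliferone 14 last by Mitsunobu etherification of the primary hydroxyl (the secondary one is neopentyl-like), arriving at 19.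

Step 10 (1,3-anti reduction directed by a tertiary carbinol). The methyl/branch differentiation in the chair may give only modest selectivity. Fallback, setting out from 22 and coming back at 24: silylate the tertiary hydroxyl with (i-Pr)2SiHCl (imidazole, DMAP, DMF) to give the 3-O-diisopropylsilyl ether of 22 F5. SnCl4-catalysed intramolecular hydrosilylation (CH2Cl2, −78 °C) delivers hydride from the tethered silicon and gives the anti-configured 2,2-diisopropyl-1,3,2-dioxasilinane of 23 F6. HF·pyridine in THF frees 23, which lactonises with PPTS as in step 10 to 24.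

**Further compounds**
F1 | step 6 | (2S)-2-hydroxy-3-methylbut-3-en-1-yl 4-methylbenzenesulfonate | C=C(C)[C@H](O)COS(=O)(=O)c1ccc(C)cc1
F2 | step 7 | (2S)-1-{[tert-butyl(dimethyl)silyl]oxy}-3-methylbut-3-en-2-ol | C=C(C)[C@H](O)CO[Si](C)(C)C(C)(C)C
F3 | step 7 | (2R,5S)-2-tert-butyl-5-({(5R)-5-[(1R)-2-{[tert-butyl(dimethyl)silyl]oxy}-1-hydroxyethyl]-5-methyl-4,5-dihydro-1,2-oxazol-3-yl}methyl)-5-methyl-1,3-dioxolan-4-one | CC(C)(C)[Si](C)(C)OC[C@@H](O)[C@@]1(C)CC(C[C@]2(C)O[C@@H](C(C)(C)C)OC2=O)=NO1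
F4 | step 7 | (2R,5S)-2-tert-butyl-5-({(5R)-5-[(1R)-1,2-dihydroxyethyl]-5-methyl-4,5-dihydro-1,2-oxazol-3-yl}methyl)-5-methyl-1,3-dioxolan-4-one | OC[C@@H](O)[C@@]1(C)CC(C[C@]2(C)O[C@@H](C(C)(C)C)OC2=O)=NO1
F5 | step 10 | 3-O-[di(propan-2-yl)silyl] ether of 22 (silicon on the tertiary C3' oxygen, ketone and mesylate unchanged) | O=c1ccc2ccc(OC[C@@H](OS(C)(=O)=O)[C@](C)(O[SiH](C(C)C)C(C)C)CC(=O)C[C@]3(C)O[C@@H](C(C)(C)C)OC3=O)cc2o1
F6 | step 10 | 2,2-di(propan-2-yl)-1,3,2-dioxasilinane of 23 (silicon bridging the C3' and C5' oxygens, anti) | O=c1ccc2ccc(OC[C@@H](OS(C)(=O)=O)[C@@]3(C)C[C@H](C[C@]4(C)O[C@@H](C(C)(C)C)OC4=O)O[Si](C(C)C)(C(C)C)O3)cc2o1
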